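**Plan**

- Retrosynthesis: after removal of a MOM group from O2' of ring B, ring A (C1 CO2Me, C3 OH, C5 OMe, C6 aroyl) is cut at C6–C1 and C6–C5. This is possible because ring A is the phenol tautomer of a cyclohexenone whose C6 can be the spiro C2 of a benzofuran-3(2H)-one fused to ring B, with the C6' oxygen as ring oxygen and the benzophenone C=O as furanone carbonyl.
- The two pieces are a 7-chloro-4-(methoxymethoxy)-6-methylbenzofuran-3(2H)-one and methyl (E)-6-methoxy-4-oxohex-2-en-5-ynoate.
- The benzofuranone is cut at O–CH2 and at the aryl–acyl bond back to chlorinated orcinol; the enynone is cut at the carbinol–alkyne bond back to a fumaraldehydate and methoxyacetylene.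
- Forward: ring B is present from the start and the furanone ring is closed on it. Ring A is then built on the furanone C2 and the furanone ring is opened in the same operation. The MOM ether is cleaved last.
- Stereochemistry: the target has no stereocentre. The (E)-alkene comes from fumarate, and the stereocentres that appear in passing (one carbinol, the spiro carbon and its neighbour) are erased by oxidation or aromatisation.

Key step: step 11

Remark: apart from chlorine, ring B of the target is symmetric about its C1'–C4' axis, so a benzofuranone closed through either phenol oxygen would converge on the same target after MOM cleavage; the route is written for the 7-chloro isomer, which closure through the more acidic, chlorine-flanked phenol should favour.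

**Route**

Step 1
Reactants: 1 orcinol (5-methylbenzene-1,3-diol)
Product: 2 4-chloro-5-methylbenzene-1,3-diol
Conditions: SO2Cl2 (1.0 equiv), Et2O, 0 °C to rt
Reagents that add atoms: sulfuryl chloride, O=S(=O)(Cl)Cl
Why: Electrophilic aromatic chlorination of the resorcinol ring should go mainly to C4, which is ortho to one hydroxyl, para to the other and ortho to the methyl group, and one equivalent of SO2Cl2 at low temperature should stop at the monochloride.

Step 2
Reactants: 2 4-chloro-5-methylbenzene-1,3-diol
Product: 3 2-chloro-1,5-bis(methoxymethoxy)-3-methylbenzene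
Conditions: MOMCl (2.5 equiv), i-Pr2NEt (3 equiv), CH2Cl2, 0 °C to rt
Reagents that add atoms: chloromethyl methyl ether, COCCl
Why: Both phenols are O-alkylated by the reactive chloromethyl ether under amine base (Williamson-type acetal formation), which installs the two groups that later direct the lithiation.

Step 3
Reactants: 3 2-chloro-1,5-bis(methoxymethoxy)-3-methylbenzene
Product: 5 2-chloro-1-[3-chloro-2,6-bis(methoxymethoxy)-4-methylphenyl]ethan-1-one, via aryllithium 4 (not isolated)
Conditions: n-BuLi (1.1 equiv), THF, 0 °C; then ClCH2C(O)N(OMe)Me (1.2 equiv), −78 to 0 °C; sat. aq. NH4Cl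
Reagents that add atoms: 2-chloro-N-methoxy-N-methylacetamide, CON(C)C(=O)CCl
Why: Directed ortho-metalation places lithium on the only carbon flanked by two MOM ethers (the aryl chloride has no ortho hydrogen, so no aryne can form), and the aryllithium is acylated once through the stable chelated adduct of the N-methoxy-N-methylamide (Weinreb ketone synthesis).

Step 4
Reactants: 5 2-chloro-1-[3-chloro-2,6-bis(methoxymethoxy)-4-methylphenyl]ethan-1-one
Product: 7 7-chloro-4-hydroxy-6-methylbenzofuran-3(2H)-one, via dihydroxyphenacyl chloride 6 (not isolated)
Conditions: HCl (3 M in MeOH), 50 °C; then NaOAc (excess), MeOH, reflux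
Reagents that add atoms: none
Why: Methanolic HCl removes both MOM acetals by acetal exchange, and the buffered reflux then closes the furanone by intramolecular Williamson etherification (5-exo-tet, the classical ring closure of 2-hydroxyphenacyl chlorides), in which the chlorine-flanked phenol, being the more acidic and so the one preferentially ionised by acetate, should supply the ring oxygen.

Step 5
Reactants: 7 7-chloro-4-hydroxy-6-methylbenzofuran-3(2H)-one
Product: 8 7-chloro-4-(methoxymethoxy)-6-methylbenzofuran-3(2H)-one
Conditions: MOMCl (1.3 equiv), i-Pr2NEt (1.6 equiv), CH2Cl2, 0 °C to rt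
Reagents that add atoms: chloromethyl methyl ether, COCCl
Why: The chelated phenol is protected as its MOM acetal by O-alkylation under an amine base that is too weak to enolise the furanone C2 methylene, so that position stays free for the key step.

Step 6
Reactants: 9 monomethyl fumarate ((E)-4-methoxy-4-oxobut-2-enoic acid)
Product: 10 methyl (E)-4-hydroxybut-2-enoate
Conditions: BH3·THF (1.0 equiv), THF, −10 °C to rt; then H2O
Reagents that add atoms: none
Why: Borane reduces the free carboxylic acid through its acyloxyborane much faster than it touches the methyl ester or the electron-poor alkene (chemoselective borane reduction of a half-ester), so the (E)-hydroxy enoate should result.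

Step 7
Reactants: 10 methyl (E)-4-hydroxybut-2-enoate
Product: 11 methyl (E)-4-oxobut-2-enoate
Conditions: Dess–Martin periodinane (1.2 equiv), NaHCO3, CH2Cl2, 0 °C to rt
Reagents that add atoms: none
Why: Dess–Martin oxidation converts the primary allylic alcohol into the aldehyde under buffered, non-aqueous conditions that leave the alkene geometry and the ester untouched.

Step 8
Reactants: 12 chloroacetaldehyde dimethyl acetal (2-chloro-1,1-dimethoxyethane)
Product: 14 methoxyacetylene (methoxyethyne), via sodium methoxyacetylide 13 (not isolated)
Conditions: NaNH2 (3 equiv), liquid NH3, −33 °C; then cold sat. aq. NaCl; distillation into a cold trap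
Reagents that add atoms: none
Why: Two amide-induced eliminations (loss of methanol, then of HCl) convert the chloroacetal into the alkoxyacetylide, the standard preparation of 1-alkoxyalkynes, and protonation releases the volatile alkyne.

Step 9
Reactants: 14 methoxyacetylene; 11 methyl (E)-4-oxobut-2-enoate
Product: 16 methyl (E)-4-hydroxy-6-methoxyhex-2-en-5-ynoate (racemic), via lithium methoxyacetylide 15 (not isolated)
Conditions: n-BuLi (1.0 equiv), THF, −78 °C; then 11, −78 °C; sat. aq. NH4Cl at −78 °C
Reagents that add atoms: none
Why: The lithium acetylide adds 1,2 to the aldehyde, by far the most electrophilic site at −78 °C (acetylide–aldehyde addition), and the new carbinol centre forms as a racemate without control because the next step removes it.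

Step 10
Reactants: 16 methyl (E)-4-hydroxy-6-methoxyhex-2-en-5-ynoate
Product: 17 methyl (E)-6-methoxy-4-oxohex-2-en-5-ynoate
Conditions: activated MnO2 (excess), CH2Cl2, 0 °C to rt
Reagents that add atoms: none
Why: Manganese dioxide oxidises the doubly activated (allylic and propargylic) alcohol under neutral conditions, as is usual for alkoxyethynyl vinyl carbinols, and so avoids acid-induced rearrangement of the alkoxyalkyne.

Step 11
Reactants: 8 7-chloro-4-(methoxymethoxy)-6-methylbenzofuran-3(2H)-one; 17 methyl (E)-6-methoxy-4-oxohex-2-en-5-ynoate
Product: 20 methyl 2-[3-chloro-2-hydroxy-6-(methoxymethoxy)-4-methylbenzoyl]-5-hydroxy-3-methoxybenzoate, via Michael adduct 18 (not isolated), via spiro cyclohexenone 19 (not isolated)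
Conditions: KOtBu (1.05 equiv), THF, −40 °C; 17 (1.2 equiv) added slowly, −40 to 0 °C; then KOtBu (1.3 equiv), t-BuOH, 0 °C to rt; sat. aq. NH4Cl
Reagents that add atoms: none
Why: Proposed new method: the potassium enolate of 8 should add through C2 to the alkene carbon of 17 that carries the ester and lies beta to the ketone (giving 18), proton transfer should regenerate the furanone enolate, and this should close ring A by conjugate addition to the methoxy-bearing alkyne carbon to give the spiro cyclohexenone 19; the second charge of base should then remove the proton alpha to the ester, expel the ring B aryloxide from the spiro carbon (E1cB) and, by enolisation of the resulting cyclohexadienone, leave ring A as a phenol with its methyl ether and free hydroxyl already differentiated. The closest known reaction type is the tert-butoxide-mediated double Michael spiroannulation of benzofuran-3(2H)-ones with alkoxyethynyl vinyl ketones to grisan-type cyclohexenones; what is new is the ester at C6' of the spirocycle, which places the aryloxy group beta to an enolisable carbonyl so that ring opening and aromatisation can follow in the same flask. The one ring closed, the six-membered ring A, forms in the 6-endo-dig mode, the 5-exo-dig alternative being an attack on the unactivated alkyne carbon alpha to the ketone. The two stereocentres formed in passing (the spiro carbon and the ester-bearing carbon) are not controlled and need not be, since both end as sp2 carbons of ring A. The selectivity required is that both new C–C bonds form beta to the central ketone, which the substrate secures because the ketone is a stronger acceptor than the ester at the alkene and polarises the ynone towards its alkoxy-bearing terminus, the fumarate-like alkene reacting first because the alkoxyalkyne is tempered by its donor oxygen. The hindered diaryl ketone is carried in as the furanone carbonyl and so is never made by attack on a fully substituted arene.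

Step 12
Reactants: 20 methyl 2-[3-chloro-2-hydroxy-6-(methoxymethoxy)-4-methylbenzoyl]-5-hydroxy-3-methoxybenzoate
Product: 21 monochlorosulochrin (methyl 2-(3-chloro-2,6-dihydroxy-4-methylbenzoyl)-5-hydroxy-3-methoxybenzoate)
Conditions: HCl (1 M in MeOH), rt to 40 °C
Reagents that add atoms: none
Why: Acid-catalysed acetal exchange with methanol removes the MOM group, which is especially labile next to the ketone, while the aryl methyl ether, the aryl chloride and the methyl ester (degenerate exchange in methanol) are unaffected.

**Compound list**

1 | orcinol (5-methylbenzene-1,3-diol) | Cc1cc(O)cc(O)c1 | starting material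
2 | 4-chloro-5-methylbenzene-1,3-diol | Cc1cc(O)cc(O)c1Cl | intermediate
3 | 2-chloro-1,5-bis(methoxymethoxy)-3-methylbenzene | Cc1cc(OCOC)cc(OCOC)c1Cl | intermediate
4 | [3-chloro-2,6-bis(methoxymethoxy)-4-methylphenyl]lithium | [Li]c1c(OCOC)cc(C)c(Cl)c1OCOC | intermediate (not isolated)
5 | 2-chloro-1-[3-chloro-2,6-bis(methoxymethoxy)-4-methylphenyl]ethan-1-one | O=C(CCl)c1c(OCOC)cc(C)c(Cl)c1OCOC | intermediate
6 | 2-chloro-1-(3-chloro-2,6-dihydroxy-4-methylphenyl)ethan-1-one | O=C(CCl)c1c(O)cc(C)c(Cl)c1O | intermediate (not isolated)
7 | 7-chloro-4-hydroxy-6-methylbenzofuran-3(2H)-one | O=C1COc2c(Cl)c(C)cc(O)c12 | intermediate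
8 | 7-chloro-4-(methoxymethoxy)-6-methylbenzofuran-3(2H)-one | O=C1COc2c(Cl)c(C)cc(OCOC)c12 | intermediate
9 | monomethyl fumarate | COC(=O)/C=C/C(=O)O | starting material
10 | methyl (E)-4-hydroxybut-2-enoate | COC(=O)/C=C/CO | intermediate
11 | methyl (E)-4-oxobut-2-enoate | COC(=O)/C=C/C=O | intermediate
12 | chloroacetaldehyde dimethyl acetal | COC(CCl)OC | starting material
13 | sodium methoxyacetylide | [Na+].[C-]#COC | intermediate (not isolated)
14 | methoxyacetylene | COC#C | intermediate
15 | lithium methoxyacetylide | [Li]C#COC | intermediate (not isolated)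
16 | methyl (E)-4-hydroxy-6-methoxyhex-2-en-5-ynoate (racemic) | COC#CC(O)/C=C/C(=O)OC | intermediate
17 | methyl (E)-6-methoxy-4-oxohex-2-en-5-ynoate | COC#CC(=O)/C=C/C(=O)OC | intermediate
18 | methyl 2-[7-chloro-4-(methoxymethoxy)-6-methyl-3-oxo-2,3-dihydrobenzofuran-2-yl]-6-methoxy-4-oxohex-5-ynoate (racemic, mixture of diastereomers) | COC#CC(=O)CC(C(=O)OC)C1Oc2c(Cl)c(C)cc(OCOC)c2C1=O | intermediate (not isolated)
19 | methyl 7-chloro-2'-methoxy-4-(methoxymethoxy)-6-methyl-3,4'-dioxo-3H-spiro[benzofuran-2,1'-cyclohex[2]ene]-6'-carboxylate (racemic, mixture of diastereomers) | COC(=O)C1CC(=O)C=C(OC)C12Oc3c(Cl)c(C)cc(OCOC)c3C2=O | intermediate (not isolated)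
20 | methyl 2-[3-chloro-2-hydroxy-6-(methoxymethoxy)-4-methylbenzoyl]-5-hydroxy-3-methoxybenzoate | COC(=O)c1cc(O)cc(OC)c1C(=O)c1c(OCOC)cc(C)c(Cl)c1O | intermediate
21 | monochlorosulochrin | COC(=O)c1cc(O)cc(OC)c1C(=O)c1c(O)cc(C)c(Cl)c1O | target

**Count and risks**

Total step count: 12. Longest linear sequence: 7 steps (steps 1 to 5, 11 and 12, from orcinol). The enynone branch takes 5 steps (6 to 10, with step 8 feeding step 9).

Steps most likely to fail:

1. Step 11 (Proposed new method). Alkoxide- or phenoxide-initiated oligomerisation of the enynone may outrun the carbon–carbon bond formation, or the cascade may halt at the spiro stage and revert by retro-Michael cleavage when forced. The fallback uses known chemistry and builds ring A by Diels–Alder benzannulation; it sets out from 3 and returns at 21.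
   - The aryllithium 4 made from 3 is formylated with DMF to 3-chloro-2,6-bis(methoxymethoxy)-4-methylbenzaldehyde F1.
   - Addition of methyl propiolate deprotonated with LiN(SiMe3)2 (THF, −78 °C) should give racemic methyl 4-[3-chloro-2,6-bis(methoxymethoxy)-4-methylphenyl]-4-hydroxybut-2-ynoate F2.
   - MnO2 should oxidise F2 to methyl 4-[3-chloro-2,6-bis(methoxymethoxy)-4-methylphenyl]-4-oxobut-2-ynoate F3.
   - The diene [(4,4-dimethoxybuta-1,3-dien-2-yl)oxy]trimethylsilane F4 (from 4,4-dimethoxybut-3-en-2-one, Me3SiCl, Et3N, ZnCl2) should add to F3 with its CH2 terminus at the alkyne carbon beta to the ketone. This gives the cycloadduct methyl 2-[3-chloro-2,6-bis(methoxymethoxy)-4-methylbenzoyl]-3,3-dimethoxy-5-(trimethylsilyloxy)cyclohexa-1,4-diene-1-carboxylate F5.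
   - Loss of methanol and desilylation on mild acidic work-up should give methyl 2-[3-chloro-2,6-bis(methoxymethoxy)-4-methylbenzoyl]-5-hydroxy-3-methoxybenzoate F6.
   - Methanolic HCl removes both MOM groups of F6 to give the target 21.

2. Step 4. The furanone may also close through the phenol oxygen remote from chlorine, so that the 5-chloro and 7-chloro benzofuranones form together. Either would end at 21, but a single compound is wanted. The fallback places chlorine after a ring closure that cannot give isomers; it sets out from 1 and returns at 7.
   - Orcinol 1 is protected (MOMCl, i-Pr2NEt) as 1,3-bis(methoxymethoxy)-5-methylbenzene F7.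
   - n-BuLi should give [2,6-bis(methoxymethoxy)-4-methylphenyl]lithium F8, which is acylated with the amide of step 3 to 2-chloro-1-[2,6-bis(methoxymethoxy)-4-methylphenyl]ethan-1-one F9.
   - Methanolic HCl gives 2-chloro-1-(2,6-dihydroxy-4-methylphenyl)ethan-1-one F10. Its two phenols are equivalent, so NaOAc can close it to one product only, 4-hydroxy-6-methylbenzofuran-3(2H)-one F11.
   - Chlorination of this phenol (SO2Cl2, CH2Cl2, −20 °C) should go para to the hydroxyl, at C7, and give 7.

3. Step 9. The lithium alkoxide of the gamma-hydroxy enoate may isomerise by proton shift to the gamma-keto ester, or the alkoxyalkynyl carbinol may rearrange to an unsaturated ester (Meyer–Schuster type) on work-up. The fallback replaces addition and oxidation by an acylative cross-coupling; it sets out from 9 and 15 and returns at 17.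
   - Oxalyl chloride and catalytic DMF convert 9 into methyl (E)-4-chloro-4-oxobut-2-enoate F12.
   - Lithium methoxyacetylide 15 is quenched with Bu3SnCl to tributyl(methoxyethynyl)stannane F13.
   - Stille-type acylation of F13 with F12 under PdCl2(PPh3)2 catalysis (toluene, rt to 50 °C) should give the enynone 17 directly.

**Further compounds**

F1 | step 11 | 3-chloro-2,6-bis(methoxymethoxy)-4-methylbenzaldehyde | O=Cc1c(OCOC)cc(C)c(Cl)c1OCOC
F2 | step 11 | methyl 4-[3-chloro-2,6-bis(methoxymethoxy)-4-methylphenyl]-4-hydroxybut-2-ynoate (racemic) | COC(=O)C#CC(O)c1c(OCOC)cc(C)c(Cl)c1OCOC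
F3 | step 11 | methyl 4-[3-chloro-2,6-bis(methoxymethoxy)-4-methylphenyl]-4-oxobut-2-ynoate | COC(=O)C#CC(=O)c1c(OCOC)cc(C)c(Cl)c1OCOC
F4 | step 11 | [(4,4-dimethoxybuta-1,3-dien-2-yl)oxy]trimethylsilane | COC(OC)=CC(=C)O[Si](C)(C)C
F5 | step 11 | methyl 2-[3-chloro-2,6-bis(methoxymethoxy)-4-methylbenzoyl]-3,3-dimethoxy-5-(trimethylsilyloxy)cyclohexa-1,4-diene-1-carboxylate | COC(=O)C1=C(C(=O)c2c(OCOC)cc(C)c(Cl)c2OCOC)C(OC)(OC)C=C(O[Si](C)(C)C)C1
F6 | step 11 | methyl 2-[3-chloro-2,6-bis(methoxymethoxy)-4-methylbenzoyl]-5-hydroxy-3-methoxybenzoate | COC(=O)c1cc(O)cc(OC)c1C(=O)c1c(OCOC)cc(C)c(Cl)c1OCOC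
F7 | step 4 | 1,3-bis(methoxymethoxy)-5-methylbenzene | Cc1cc(OCOC)cc(OCOC)c1
F8 | step 4 | [2,6-bis(methoxymethoxy)-4-methylphenyl]lithium | [Li]c1c(OCOC)cc(C)cc1OCOC
F9 | step 4 | 2-chloro-1-[2,6-bis(methoxymethoxy)-4-methylphenyl]ethan-1-one | O=C(CCl)c1c(OCOC)cc(C)cc1OCOC
F10 | step 4 | 2-chloro-1-(2,6-dihydroxy-4-methylphenyl)ethan-1-one | O=C(CCl)c1c(O)cc(C)cc1O
F11 | step 4 | 4-hydroxy-6-methylbenzofuran-3(2H)-one | O=C1COc2cc(C)cc(O)c12
F12 | step 9 | methyl (E)-4-chloro-4-oxobut-2-enoate | COC(=O)/C=C/C(=O)Cl
F13 | step 9 | tributyl(methoxyethynyl)stannane | CCCC[Sn](CCCC)(CCCC)C#COC
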